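Read the plateau first.

common to all: X 1.5 M
- Friday's: Z 1.5 M; run made earlier
- Tuesday's: Z 2.2 M; run made earlier
- flask: Z 3.00 M; time 15 d

| run | time / d | G / % | X / % |
|---|---|---|---|
| Friday's | 0.167 | 9.7 | 0.3 |
| Friday's | 0.417 | 19.4 | 0.6 |
| Friday's | 1.25 | 19.2 | 0 |
| Friday's | 4.00 | 14.4 | 0.4 |
| Friday's | 12.0 | 14.4 | 0 |
| Tuesday's | 0.167 | 13.5 | 0.6 |
| Tuesday's | 0.417 | 27.2 | 0 |
| Tuesday's | 1.25 | 25.1 | 0 |
| Tuesday's | 4.00 | 18.5 | 0.5 |
| Tuesday's | 12.0 | 19.1 | 0.3 |

(each reading ± 0.5 percentage points)

- the best time, 15 d at the latest, for G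
- the amount of G, in percent of the X charged, at that time
- the first time at which G reaches 25%, in the same percent, in d

- the numbers in the tables scatter by 0.5 percentage points (one standard deviation)

In Friday's and Tuesday's runs, G climbs steeply, has its highest reading at 0.417 d, and sinks to a flat level by 4.00 d. I scale the early readings by [Z] and average the two runs, which draws my own curve for the flask. On that estimated curve G starts steeply, reaching 18.9% at 0.167 d and 37.9% at 0.417 d. Between those two points the curve crosses 25% at about 0.247 d. The knee lies between 0.417 d and 1.25 d, so I take the second height as my summit.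

For the level, I divide the mean of the last two readings by the highest reading. This gives 0.742 on Friday's run and 0.691 on Tuesday's. I carry their mean, 0.717, and call it the keep: the share of the highest reading of G that stays in the plateau. It is a rough gauge of kinetic against thermodynamic control. My flask therefore levels near 27.2%.

The forecast gives 36% at 0.7 d, reaches 25% at 0.27 d, and reads the fall as “a reversible loss or equilibrium”. My summit stands higher than its figure.

The flask gives 35.9% at 0.598 d, reaches 25% at 0.237 d, and holds 23.5% at 15.0 d.

    X → Q (k = 0.0215 min⁻¹)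
    Z → E (k = 0.0109 min⁻¹)
    Q + E → G (k = 6.34 × 10⁻⁴ L mol⁻¹ min⁻¹)
    G ⇌ D (K = 2.30, k = 0.00110 min⁻¹)
    Z ⇌ J (K = 0.540, k = 0.00102 min⁻¹)
    E → L (k = 7.63 × 10⁻⁴ min⁻¹)

The flask's own keep is 0.655, less than the carried value. Without the conversion of G into D, both ways, the highest G in this flask rises from 35.9% to 77.6%, so that step already weighs on the summit. In the neighbour charged with 0.75 M of Z, the keep applied to its summit of 11.7% gives 8.39%, and that neighbour ends at 7.78%.

(The readings come from a simulation with made-up constants; scatter was added.)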